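**Plan**
- Retrosynthesis: the C15 ketone (allylic oxidation) and the C16=C17 methylene (Peterson olefination) are removed first. Ring C is then cut at C11–C12 and ring D at C13–C16 in one stroke. This leaves a spiro-lactone whose C8 carries an acryloyl arm (C14–C13=C12) and a 2-oxo-3-silylpropyl arm (C15–C16–C17), and whose C9 carries the C11 aldehyde.
- Further cuts: C8–C15 (alkylation), C8–C14 (aldol, then oxidation), C9–C11 (conjugate addition), C10–C9 and the lactone (Michael addition to methyl propiolate, lactonisation), C5–C6 and C10–C20 on 4,4-dimethylcyclohexenone.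
- Forward: ring A, then the lactone ring, then the C9 and C8 substituents; one SmI2 operation closes ring C (C11–C12) and then ring D (C13–C16); redox adjustment finishes.
- Stereochemistry: C5 comes from a rhodium/BINAP 1,4-addition, the only external source. C10, C1, C9 and C8 follow by substrate control relayed from C5. C11 and C13 are set in the key step, C14 by a samarium-chelated reduction directed by the transient C16 hydroxyl.
- Enabling feature: C8 is a quaternary carbon flanked by three carbonyl-level carbons (C7, C14, C15) next to C9. The C11 aldehyde therefore lies 1,5 to the acryloyl terminus C12, and the derived C13 enolate lies 1,5 to C16. C13 becomes a bridgehead of the bicyclo[3.2.1]octane, so its configuration is forced.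

Key step: step 12

Remark: atoms are numbered as in ent-kaurane (C7 lactone carbonyl, C20 lactone CH2, C14 bridging carbinol, C15 ketone). α means the face of ring A that carries C20 and the C1 oxygen; β means the face of H-5 and H-9.
Remark: 3-(phenylsulfonyl)propanal (14) and [2-(chloromethyl)allyl]trimethylsilane (18) are taken as purchasable; 14 is otherwise one step from acrolein and sodium benzenesulfinate.
Remark: the SMILES of 16, 17 and 26 leave one centre open where a mixture forms that is erased in the following step.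

Step 1
Reactants: 1 4,4-dimethylcyclohex-2-en-1-one; 2 hex-1-yne
Product: 4 silyl enol ether (S)-3-[(E)-hex-1-enyl]-4,4-dimethyl-1-(trimethylsilyloxy)cyclohex-1-ene, via hexenylzirconocene chloride 3 (not isolated)
Conditions: 2, Cp2Zr(H)Cl, THF, rt; then 1, [Rh(cod)(MeCN)2]BF4 (5 mol%), (R)-BINAP (6 mol%), rt; then TMSCl, 0 °C
Reagents that add atoms: chlorotrimethylsilane C[Si](C)(C)Cl
Why: Hydrozirconation gives the (E)-alkenylzirconocene, whose rhodium/BINAP-catalysed asymmetric 1,4-addition (Hayashi type) should set C5 by catalyst control and leave a regiodefined zirconium enolate that TMSCl traps as the silyl enol ether.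

Step 2
Reactants: 4 silyl enol ether
Product: 5 formyl ketone (R)-3-[(E)-hex-1-enyl]-2-(hydroxymethylidene)-4,4-dimethylcyclohexan-1-one
Conditions: MeLi, THF, 0 °C; then HCO2CH2CF3, −78 °C; aq. NH4Cl
Reagents that add atoms: 2,2,2-trifluoroethyl formate O=COCC(F)(F)F
Why: MeLi releases the regiodefined lithium enolate, which should be C-formylated at C10 (Claisen-type formylation) to give the 1,3-dicarbonyl needed for the next step.

Step 3
Reactants: 5 formyl ketone; 6 methyl propiolate
Product: 7 quaternary aldehyde (Z)-enoate (C20 formyl cis and C9 arm trans to the C5 hexenyl group)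
Conditions: 6, DBU (10 mol%), MeCN, −20 °C
Reagents that add atoms: none
Why: Michael addition of the 1,3-dicarbonyl to the ynoate should create quaternary C10 with the acceptor entering anti to the C5 side chain (held pseudo-axial by allylic strain), and protonation of the allenoate anti to the bulky substituent should give the (Z)-enoate.

Step 4
Reactants: 7 quaternary aldehyde (Z)-enoate
Product: 9 keto spiro-lactone (C1 ketone; C8=C9 unsaturated 7,20-lactone), via hydroxy ester 8 (not isolated)
Conditions: NaBH4, MeOH/CH2Cl2, −78 °C; then PPTS, CH2Cl2, rt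
Reagents that add atoms: none
Why: The aldehyde should be reduced faster than the hindered C1 ketone or the conjugated ester, and the (Z)-hydroxy enoate then closes to the six-membered unsaturated lactone (lactonisation).

Step 5
Reactants: 9 keto spiro-lactone
Product: 11 diol spiro-lactone (1α-OH; C6 OH), via keto aldehyde 10 (not isolated)
Conditions: O3, CH2Cl2/MeOH, −78 °C; Me2S; then NaBH4, CeCl3·7H2O, MeOH, −78 to 0 °C
Reagents that add atoms: ozone [O-][O+]=O
Why: Ozonolysis should cleave the electron-rich hexenyl alkene and spare the electron-poor lactone alkene, and Luche reduction then reduces the C6 aldehyde and the C1 ketone 1,2-selectively, hydride entering C1 axially (away from the axial C20) to give the equatorial 1α-alcohol.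

Step 6
Reactants: 11 diol spiro-lactone
Product: 12 C6 TBDPS ether
Conditions: TBDPSCl, imidazole, CH2Cl2, 0 °C
Reagents that add atoms: tert-butyl(chloro)diphenylsilane CC(C)(C)[Si](Cl)(c1ccccc1)c1ccccc1
Why: Silylation should be selective for the primary C6 alcohol over the hindered secondary C1 alcohol.

Step 7
Reactants: 12 C6 TBDPS ether
Product: 13 C1 acetate
Conditions: Ac2O, DMAP, pyridine, CH2Cl2, rt
Reagents that add atoms: acetic anhydride CC(=O)OC(C)=O
Why: DMAP-catalysed acetylation installs the acetate of the target early, which is possible because no strongly basic step follows.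

Step 8
Reactants: 13 C1 acetate; 14 3-(phenylsulfonyl)propanal
Product: 16 β-hydroxy lactone (C9 vinyl with H-9 β; C8 side chain trans to the vinyl group), via silyl ketene acetal 15 (not isolated)
Conditions: (CH2=CH)2CuLi, TMSCl, THF, −78 °C; then 14, BF3·OEt2, CH2Cl2, −78 °C
Reagents that add atoms: lithium divinylcuprate [Li+].C=C[Cu-]C=C
Why: The TMSCl-accelerated cuprate 1,4-addition should deliver vinyl (the C11 precursor) to C9 from the face away from the C5 CH2OTBDPS group, and the Mukaiyama aldol of the ketene acetal attaches the masked acrolein (C14–C12) trans to the vinyl group without a basic enolate.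

Step 9
Reactants: 16 β-hydroxy lactone
Product: 17 β-keto lactone
Conditions: Dess–Martin periodinane, NaHCO3, CH2Cl2, rt
Reagents that add atoms: none
Why: Dess–Martin oxidation merges the carbinol epimers into the C14 ketone, while the sulfone keeps the future vinyl ketone masked so that the enolisable C8 cannot close onto it by oxa-Michael addition.

Step 10
Reactants: 17 β-keto lactone; 18 [2-(chloromethyl)prop-2-en-1-yl]trimethylsilane
Product: 20 C8-quaternary enone allylsilane, via allylated sulfone 19 (not isolated)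
Conditions: 18, Cs2CO3, NaI (cat.), MeCN, 0 °C to rt; then DBU, rt
Reagents that add atoms: none
Why: C-allylation of the soft β-keto lactone enolate should occur anti to the C9 vinyl group, placing the acyl arm cis and the C15 arm trans to C11 at quaternary C8, and E1cB loss of benzenesulfinate then unveils the vinyl ketone only after C8 is blocked.

Step 11
Reactants: 20 C8-quaternary enone allylsilane
Product: 21 keto aldehyde cascade precursor (C9 CHO; C8 acryloyl and CH2C(=O)CH2SiMe3)
Conditions: O3, CH2Cl2, pyridine, −78 °C; PPh3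
Reagents that add atoms: ozone [O-][O+]=O
Why: Ozonolysis should cleave the two electron-rich terminal alkenes (C9 vinyl to the C11 aldehyde, allylsilane to the α-silyl ketone) and leave the electron-poor acryloyl alkene.

Step 12
Reactants: 21 keto aldehyde cascade precursor
Product: 23 tetracyclic aldol (11β-OH; 14-ketone; 16-OH; 16-CH2SiMe3), via samarium enolate 22 (not isolated)
Conditions: SmI2 (3 equiv), THF, −78 to −20 °C, no proton source; sat. aq. NH4Cl
Reagents that add atoms: none
Why: SmI2 transfers an electron to the C11 aldehyde (or to the activated vinyl ketone; both entries lead to the same bond), and ring C closes by 6-endo-trig attack of C11 on C12, the terminus of the acryloyl arm whose carbonyl C14 lies inside the new ring; a second electron gives the trivalent samarium enolate C13=C14–O, which closes ring D by aldol addition of C13 to the C16 ketone (five-membered, 5-(enolendo)-exo-trig; the axial lobe of the C13 enolate carbon in the six-membered ring points at the axial C15 arm, which offsets the poor overlap usual for this mode). The closest known reaction type is the SmI2 ketyl–olefin cyclisation/aldol cascade of aldehyde-tethered unsaturated lactones used for related ent-kauranoid cores. C11 should be set in a chair-like transition state with the samarium-bound oxygen equatorial and anti to the C9–C10 bond (hydroxyl cis to H-9); C13 is a bridgehead and can only form with C12 and C16 on the face of ring C that carries C15; the C16 carbinol forms with its oxygen held by samarium next to the C14 oxygen and is erased later. Which arm of C8 enters ring C follows from the C8 configuration set in step 10 (acryloyl cis to C11). The step needs C–C coupling to outrun pinacol coupling of C11 with C16 and plain reduction of the enone: the aldehyde and the vinyl ketone are far easier to reduce than the hindered α-silyl ketone, the six-ring closure onto the polarised enone is fast, and the enolate survives until the aldol because no proton source is present.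

Step 13
Reactants: 23 tetracyclic aldol
Product: 25 11β,14-diol with 16-methylene group, via triol silane 24 (not isolated)
Conditions: SmI2, MeOH, THF, 0 °C; then p-TsOH·H2O (cat.), CH2Cl2, 0 °C
Reagents that add atoms: none
Why: In the samarium-mediated reduction of this β-hydroxy ketone (Keck type), samarium bound to the C16 hydroxyl should hold the C14 ketyl oxygen on the side of the C15–C16 bridge so that the proton arrives from the opposite face (natural 14-OH), and acid-promoted Peterson elimination of the β-hydroxysilane then gives only the C16=C17 alkene.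

Step 14
Reactants: 25 11β,14-diol with 16-methylene group
Product: 26 15-hydroxy compound (C15 epimers)
Conditions: SeO2 (cat.), t-BuOOH, CH2Cl2, rt
Reagents that add atoms: tert-butyl hydroperoxide CC(C)(C)OO
Why: Selenium dioxide allylic oxidation (ene, then [2,3]-shift) can only occur at C15, because the other allylic position C13 is a bridgehead.

Step 15
Reactants: 26 15-hydroxy compound
Product: 27 enone (6-O-TBDPS ether of the target)
Conditions: MnO2, CH2Cl2, rt
Reagents that add atoms: none
Why: MnO2 should oxidise only the allylic C15 alcohol and leave the non-allylic C11 and C14 alcohols, giving the 15-oxo-16-ene unit.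

Step 16
Reactants: 27 enone
Product: 28 target CNP0225182.1
Conditions: HF·pyridine, THF/pyridine, 0 °C to rt
Reagents that add atoms: none
Why: Fluoride-mediated desilylation frees the C6 alcohol under conditions that the acetate, the lactone, the enone and the β-hydroxy ketone should tolerate.

**Compound list**
1 | 4,4-dimethylcyclohex-2-en-1-one | CC1(C)CCC(=O)C=C1 | starting material
2 | hex-1-yne | CCCCC#C | starting material
3 | chlorobis(cyclopentadienyl)[(E)-hex-1-enyl]zirconium | CCCC/C=C/[Zr](Cl)(C1C=CC=C1)C1C=CC=C1 | intermediate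
4 | (S)-3-[(E)-hex-1-enyl]-4,4-dimethyl-1-(trimethylsilyloxy)cyclohex-1-ene | C[Si](C)(C)OC1=C[C@H](/C=C/CCCC)C(C)(C)CC1 | intermediate
5 | (R)-3-[(E)-hex-1-enyl]-2-(hydroxymethylidene)-4,4-dimethylcyclohexan-1-one (enol form of the 2-formyl ketone) | OC=C1C(=O)CCC(C)(C)[C@H]1/C=C/CCCC | intermediate
6 | methyl propiolate | C#CC(=O)OC | starting material
7 | methyl (Z)-3-[1-formyl-2-[(E)-hex-1-enyl]-3,3-dimethyl-6-oxocyclohexyl]prop-2-enoate; formyl (C20) cis and propenoate arm (C9) trans to the hexenyl group | O=C[C@@]1(/C=C\C(=O)OC)C(=O)CCC(C)(C)[C@H]1/C=C/CCCC | intermediate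
8 | primary alcohol from 7 (C20 CH2OH) | OC[C@@]1(/C=C\C(=O)OC)C(=O)CCC(C)(C)[C@H]1/C=C/CCCC | intermediate
9 | keto spiro-lactone: ring A C1 ketone spiro-fused at C10 to the 5,6-dihydro-2H-pyran-2-one O–C20–C10–C9=C8–C7(=O); C5 (E)-hexenyl cis to C20 | O=C1C=C[C@]2(CO1)C(=O)CCC(C)(C)[C@H]2/C=C/CCCC | intermediate
10 | C6 aldehyde from 9 (hexenyl group cleaved) | O=C1C=C[C@]2(CO1)C(=O)CCC(C)(C)[C@H]2C=O | intermediate
11 | diol spiro-lactone: 1α-OH (equatorial, cis to C20) and C6 CH2OH | O=C1C=C[C@]2(CO1)[C@@H](O)CCC(C)(C)[C@H]2CO | intermediate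
12 | 6-O-TBDPS ether of 11 | O=C1C=C[C@]2(CO1)[C@@H](O)CCC(C)(C)[C@H]2CO[Si](c1ccccc1)(c1ccccc1)C(C)(C)C | intermediate
13 | 1α-acetate of 12 | O=C1C=C[C@]2(CO1)[C@@H](OC(C)=O)CCC(C)(C)[C@H]2CO[Si](c1ccccc1)(c1ccccc1)C(C)(C)C | intermediate
14 | 3-(phenylsulfonyl)propanal | O=CCCS(=O)(=O)c1ccccc1 | starting material
15 | trimethylsilyl ketene acetal of the 9-vinyl lactone (H-9 β) | C[Si](C)(C)OC1=C[C@@H](C=C)[C@]2(CO1)[C@@H](OC(C)=O)CCC(C)(C)[C@H]2CO[Si](c3ccccc3)(c3ccccc3)C(C)(C)C | intermediate
16 | β-hydroxy lactone: 9-vinyl (H-9 β); C8 carries H and the 1-hydroxy-3-(phenylsulfonyl)propyl group trans to the vinyl group; carbinol epimers | O=C1OC[C@]2([C@@H](OC(C)=O)CCC(C)(C)[C@H]2CO[Si](c3ccccc3)(c3ccccc3)C(C)(C)C)[C@H](C=C)[C@H]1C(O)CCS(=O)(=O)c1ccccc1 | intermediate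
17 | β-keto lactone: C8 carries the 3-(phenylsulfonyl)propanoyl group; C8 enolisable | O=C1OC[C@]2([C@@H](OC(C)=O)CCC(C)(C)[C@H]2CO[Si](c3ccccc3)(c3ccccc3)C(C)(C)C)[C@H](C=C)C1C(=O)CCS(=O)(=O)c1ccccc1 | intermediate
18 | [2-(chloromethyl)prop-2-en-1-yl]trimethylsilane | C=C(CCl)C[Si](C)(C)C | starting material
19 | C8-quaternary sulfone: acyl arm cis and 2-(trimethylsilylmethyl)allyl arm trans to the C9 vinyl group | O=C1OC[C@]2([C@@H](OC(C)=O)CCC(C)(C)[C@H]2CO[Si](c3ccccc3)(c3ccccc3)C(C)(C)C)[C@H](C=C)[C@@]1(C(=O)CCS(=O)(=O)c1ccccc1)CC(=C)C[Si](C)(C)C | intermediate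
20 | C8-quaternary enone allylsilane (acryloyl arm C14(=O)–C13H=C12H2) | O=C1OC[C@]2([C@@H](OC(C)=O)CCC(C)(C)[C@H]2CO[Si](c3ccccc3)(c3ccccc3)C(C)(C)C)[C@H](C=C)[C@@]1(C(=O)C=C)CC(=C)C[Si](C)(C)C | intermediate
21 | cascade precursor: C9 CHO (C11); C8 acryloyl and CH2C(=O)CH2SiMe3 arms | O=C1OC[C@]2([C@@H](OC(C)=O)CCC(C)(C)[C@H]2CO[Si](c3ccccc3)(c3ccccc3)C(C)(C)C)[C@H](C=O)[C@@]1(C(=O)C=C)CC(=O)C[Si](C)(C)C | intermediate
22 | tricyclic samarium alkoxide enolate: ring C closed; C11 O–SmI2; C13=C14 O–SmI2 | O=C1OC[C@]2([C@@H](OC(C)=O)CCC(C)(C)[C@H]2CO[Si](c4ccccc4)(c4ccccc4)C(C)(C)C)[C@@H]3[C@@H](O[Sm](I)I)CC=C(O[Sm](I)I)[C@]13CC(=O)C[Si](C)(C)C | intermediate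
23 | tetracyclic aldol: 11β-OH; 14-ketone; 16-OH on the side of C14; 16-CH2SiMe3 | C[Si](C)(C)C[C@@]1(O)C[C@@]23C(=O)OC[C@]4([C@@H](OC(C)=O)CCC(C)(C)[C@H]4CO[Si](c5ccccc5)(c5ccccc5)C(C)(C)C)[C@@H]2[C@@H](O)C[C@@H]1C3=O | intermediate
24 | 11,14,16-triol silane (14-OH on the side of the C15–C16 bridge) | C[Si](C)(C)C[C@@]1(O)C[C@@]23C(=O)OC[C@]4([C@@H](OC(C)=O)CCC(C)(C)[C@H]4CO[Si](c5ccccc5)(c5ccccc5)C(C)(C)C)[C@@H]2[C@@H](O)C[C@@H]1[C@H]3O | intermediate
25 | 11β,14-diol with 16-methylene group and C15 CH2 | C=C1C[C@@]23C(=O)OC[C@]4([C@@H](OC(C)=O)CCC(C)(C)[C@H]4CO[Si](c5ccccc5)(c5ccccc5)C(C)(C)C)[C@@H]2[C@@H](O)C[C@@H]1[C@H]3O | intermediate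
26 | 15-hydroxy derivative of 25 (C15 epimers) | C=C1C(O)[C@@]23C(=O)OC[C@]4([C@@H](OC(C)=O)CCC(C)(C)[C@H]4CO[Si](c5ccccc5)(c5ccccc5)C(C)(C)C)[C@@H]2[C@@H](O)C[C@@H]1[C@H]3O | intermediate
27 | 6-O-TBDPS ether of the target | C=C1C(=O)[C@@]23C(=O)OC[C@]4([C@@H](OC(C)=O)CCC(C)(C)[C@H]4CO[Si](c5ccccc5)(c5ccccc5)C(C)(C)C)[C@@H]2[C@@H](O)C[C@@H]1[C@H]3O | intermediate
28 | CNP0225182.1 (1α-acetoxy-6,11β,14-trihydroxy-15-oxo-6,7-seco-ent-kaur-16-en-7,20-olide) | C=C1C(=O)[C@@]23C(=O)OC[C@]4([C@@H](OC(C)=O)CCC(C)(C)[C@H]4CO)[C@@H]2[C@@H](O)C[C@@H]1[C@H]3O | target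

Total step count: 16. Longest linear sequence: 16 steps (from 1).

**Steps most likely to fail**

Step 12. The cascade may be diverted by pinacol-type coupling of the C11 ketyl with the C16 ketone, by plain reduction of the vinyl ketone, or by protonation of the samarium enolate before ring D closes. Fallback, from 17, rejoining the route at 25: the C15 arm is changed so that no second ketone is present, and the two rings are closed one after the other. 17 is C-propargylated (propargyl bromide, Cs2CO3, MeCN) to the propargyl sulfone F1. DBU gives the propargyl enone F2. Ozonolysis of the C9 vinyl group gives the aldehyde F3. SmI2, LiBr and t-BuOH in THF at −78 °C close ring C by the same 6-endo ketyl–olefin addition, now with protonation of the enolate, to give the hydroxy ketone F4. TMSOTf and Et3N give the bis-silyl compound F5, with a C11 silyl ether and a C13=C14 silyl enol ether (the only enolisable direction). A gold-catalysed 5-exo-dig Conia-ene-type cyclisation ([(JohnPhos)Au(MeCN)]SbF6, CH2Cl2/MeOH) closes ring D, sets the 16-methylene group and removes the silyl groups, giving the methylene ketone F6. An equilibrating Meerwein–Ponndorf–Verley reduction (Al(Oi-Pr)3, i-PrOH) of the C14 ketone then gives 25.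

Step 13. Hydrogen may be delivered to C14 from the side of the C15–C16 bridge (poor facial selectivity), or the aldol 23 may open by retro-aldol reaction before it is reduced. Fallback, from 23, rejoining the route at 27: the C14 configuration is corrected under thermodynamic control once C15 is a ketone. Reduction of 23 and the same Peterson elimination would then give mainly the 14-epimeric diol F7, which is carried through the selenium dioxide oxidation to the 14-epi 15-alcohol F8 and through the MnO2 oxidation to the 14-epi enone F9. Catalytic t-BuOK in t-BuOH/THF at 0 °C then opens and re-closes the C8–C14 bond (retro-aldol/aldol through the C8 enolate stabilised by C7 and C15). This should funnel F9 into the less congested natural epimer 27, whose 14-OH is turned away from C10.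

Step 8. Addition at the neopentyl C9 next to the spiro centre may be slow, or the cuprate may attack the wrong face of the lactone. Fallback, from 13, rejoining the route at 16: catalyst control replaces substrate control. Chloro(vinyl)zirconocene (from Cp2ZrCl2 and vinylmagnesium bromide), [Rh(cod)(MeCN)2]BF4 and the matching BINAP enantiomer add the vinyl group to C9, TMSCl gives the same ketene acetal 15, and the Mukaiyama aldol with 14 is run as before to give 16. No new compound arises.

**Further compounds**
F1 | step 12 | propargyl sulfone: C8 carries the 3-(phenylsulfonyl)propanoyl arm cis and the propargyl arm trans to the C9 vinyl group | O=C1OC[C@]2([C@@H](OC(C)=O)CCC(C)(C)[C@H]2CO[Si](c3ccccc3)(c3ccccc3)C(C)(C)C)[C@H](C=C)[C@@]1(C(=O)CCS(=O)(=O)c1ccccc1)CC#C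
F2 | step 12 | propargyl enone (C8 acryloyl and propargyl arms; C9 vinyl) | O=C1OC[C@]2([C@@H](OC(C)=O)CCC(C)(C)[C@H]2CO[Si](c3ccccc3)(c3ccccc3)C(C)(C)C)[C@H](C=C)[C@@]1(C(=O)C=C)CC#C
F3 | step 12 | aldehyde (C9 CHO; C8 acryloyl and propargyl arms) | O=C1OC[C@]2([C@@H](OC(C)=O)CCC(C)(C)[C@H]2CO[Si](c3ccccc3)(c3ccccc3)C(C)(C)C)[C@H](C=O)[C@@]1(C(=O)C=C)CC#C
F4 | step 12 | hydroxy ketone (ring C closed; 11β-OH; 14-ketone; C8 propargyl) | O=C1OC[C@]2([C@@H](OC(C)=O)CCC(C)(C)[C@H]2CO[Si](c4ccccc4)(c4ccccc4)C(C)(C)C)[C@@H]3[C@@H](O)CCC(=O)[C@]13CC#C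
F5 | step 12 | bis-silyl compound (C11 OSiMe3; C13=C14 OSiMe3 enol ether) | O=C1OC[C@]2([C@@H](OC(C)=O)CCC(C)(C)[C@H]2CO[Si](c4ccccc4)(c4ccccc4)C(C)(C)C)[C@@H]3[C@@H](O[Si](C)(C)C)CC=C(O[Si](C)(C)C)[C@]13CC#C
F6 | step 12 | methylene ketone (tetracycle; 11β-OH; 14-ketone; 16-methylene) | C=C1C[C@@]23C(=O)OC[C@]4([C@@H](OC(C)=O)CCC(C)(C)[C@H]4CO[Si](c5ccccc5)(c5ccccc5)C(C)(C)C)[C@@H]2[C@@H](O)C[C@@H]1C3=O
F7 | step 13 | 14-epimeric diol (14-epimer of 25) | C=C1C[C@@]23C(=O)OC[C@]4([C@@H](OC(C)=O)CCC(C)(C)[C@H]4CO[Si](c5ccccc5)(c5ccccc5)C(C)(C)C)[C@@H]2[C@@H](O)C[C@@H]1[C@@H]3O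
F8 | step 13 | 14-epi 15-alcohol (14-epimer of 26; C15 epimers) | C=C1C(O)[C@@]23C(=O)OC[C@]4([C@@H](OC(C)=O)CCC(C)(C)[C@H]4CO[Si](c5ccccc5)(c5ccccc5)C(C)(C)C)[C@@H]2[C@@H](O)C[C@@H]1[C@@H]3O
F9 | step 13 | 14-epi enone (14-epimer of 27) | C=C1C(=O)[C@@]23C(=O)OC[C@]4([C@@H](OC(C)=O)CCC(C)(C)[C@H]4CO[Si](c5ccccc5)(c5ccccc5)C(C)(C)C)[C@@H]2[C@@H](O)C[C@@H]1[C@@H]3O
F0 | step 8 | none | none
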